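Ring B is grown on the C3 methylene instead of being prenylated as a phenol: a phenol whose ring carbons carry OH, an ortho prenyl group and a para C3 substituent is the dehydrogenated form of a 2-prenyl-4-alkylcyclohex-2-enone. The whole plan rests on cutting that enone into a (4R,5S)-4-aroyloxy-5-aryl-5-silyloxypentanal, which already holds ring A, the syringate and both stereocentres, and 7-methylocta-1,6-dien-3-one. One amine-catalysed Robinson annulation (enamine Michael addition, then aldol condensation) forms both new ring B bonds and closes the six-membered ring; Saegusa dehydrogenation later aromatises it and buffered fluoride removes the three silyl groups.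

Key step: step 11

Assumption: the target is (1S,2R), the 1,2-anti arrangement; the (R)-diarylprolinol silyl ether is taken to give the (R)-α-aroyloxy aldehyde by attack on the enamine face away from its diphenyl(silyloxy)methyl group, a sense to be confirmed on the first batch.

Abbreviations: TBS = tert-butyldimethylsilyl, TBSO = tert-butyldimethylsilyloxy, TMS = trimethylsilyl.

Step 1
Reactants: 1 2-methylbut-3-en-2-ol
Product: 3 ethyl 5-methylhex-4-enoate, via mixed ketene acetal 2 (not isolated)
Conditions: MeC(OEt)3, EtCO2H (cat.), 140 °C, EtOH distilled off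
Reagents that add atoms: triethyl orthoacetate CCOC(C)(OCC)OCC
Why: Johnson–Claisen rearrangement: acid-catalysed exchange gives the allyl ketene acetal, whose chair [3,3]-sigmatropic shift forms the new C–C bond at the alkene terminus and leaves the trisubstituted alkene of the future prenyl group; no stereocentre is involved.

Step 2
Reactants: 3 ethyl 5-methylhex-4-enoate
Product: 4 N-methoxy-N,5-dimethylhex-4-enamide
Conditions: MeNH(OMe)·HCl, i-PrMgCl, THF, −20 °C
Reagents that add atoms: N,O-dimethylhydroxylamine hydrochloride CNOC.Cl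
Why: Weinreb amide formation by aminolysis of the ester with the magnesium amide generated in the flask, a standard conversion that the remote alkene does not disturb.

Step 3
Reactants: 4 N-methoxy-N,5-dimethylhex-4-enamide
Product: 5 7-methylocta-1,6-dien-3-one
Conditions: CH2=CHMgBr, THF, 0 °C; inverse quench into cold 1 M HCl
Reagents that add atoms: vinylmagnesium bromide C=C[Mg]Br
Why: Weinreb ketone synthesis: the N-methoxy-N-methylamide accepts one vinyl group only, and the cold acidic inverse quench protonates the liberated amine before it can add to the new vinyl ketone, which is used fresh.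

Step 4
Reactants: 6 syringic acid (4-hydroxy-3,5-dimethoxybenzoic acid)
Product: 8 4-(TBSO)-3,5-dimethoxybenzoic acid, via bis-silylated ester 7 (not isolated)
Conditions: TBSCl (2.2 equiv), imidazole, DMF, rt; then AcOH/THF/H2O, rt
Reagents that add atoms: tert-butyldimethylsilyl chloride CC(C)(C)[Si](C)(C)Cl
Why: Exhaustive silylation followed by selective hydrolysis of the much more labile silyl ester under mild acid, to which the aryl silyl ether is stable.

Step 5
Reactants: 8 4-(TBSO)-3,5-dimethoxybenzoic acid (2 equiv; both aroyl groups of the peroxide come from it)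
Product: 9 bis[4-(TBSO)-3,5-dimethoxybenzoyl] peroxide
Conditions: 8 (2.0 equiv), 30% aq. H2O2 (1.0 equiv), DCC (2.1 equiv), DMAP (cat.), CH2Cl2, −10 to 0 °C, dark
Reagents that add atoms: hydrogen peroxide OO; second molecule of 4-(TBSO)-3,5-dimethoxybenzoic acid 8 COc1cc(C(=O)O)cc(OC)c1O[Si](C)(C)C(C)(C)C
Why: Carbodiimide-mediated diacyl peroxide synthesis: two molecules of the DCC-activated acid acylate the two oxygens of one molecule of hydrogen peroxide under neutral conditions that leave the aryl silyl ether intact; the peroxide is to be kept cold, shielded and used without storage.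

Step 6
Reactants: 10 4-bromo-3-methoxyphenol
Product: 11 (4-bromo-3-methoxyphenoxy)(tert-butyl)dimethylsilane
Conditions: TBSCl, imidazole, CH2Cl2, rt
Reagents that add atoms: tert-butyldimethylsilyl chloride CC(C)(C)[Si](C)(C)Cl
Why: Routine phenol silylation, which removes the acidic proton before the Grignard reagent is made; the silyloxy group sits para to bromine, so no silyl shift to carbon can follow metalation.

Step 7
Reactants: 12 hex-5-enal; 9 bis[4-(TBSO)-3,5-dimethoxybenzoyl] peroxide
Product: 13 (2R)-1-oxohex-5-en-2-yl 4-(TBSO)-3,5-dimethoxybenzoate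
Conditions: (R)-2-[diphenyl(trimethylsilyloxy)methyl]pyrrolidine (10 mol %), hydroquinone (10 mol %), THF, 0 °C; aq. NaHCO3 wash, used at once
Reagents that add atoms: none
Why: Enamine-catalysed α-acyloxylation of an aldehyde with a diaroyl peroxide: the E-enamine attacks one peroxide oxygen from the face opposite the diphenyl(silyloxy)methyl group, which sets C2 as R, while hydroquinone suppresses radical decomposition and the terminal alkene is a spectator.

Step 8
Reactants: 11 (4-bromo-3-methoxyphenoxy)(tert-butyl)dimethylsilane; 13 (2R)-1-oxohex-5-en-2-yl 4-(TBSO)-3,5-dimethoxybenzoate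
Product: 15 (1S,2R)-1-hydroxy-1-[4-(TBSO)-2-methoxyphenyl]hex-5-en-2-yl 4-(TBSO)-3,5-dimethoxybenzoate, via aryl Grignard reagent 14 (not isolated)
Conditions: 11, Mg, LiCl, THF, rt; then 13, THF, −78 °C; then AcOH, −78 °C
Reagents that add atoms: none
Why: Grignard addition under polar Felkin–Anh control: the aryl group attacks the aldehyde anti to the C2–O bond and past the C2 hydrogen, so the existing R centre sets C1 as S (1,2-anti); the aldehyde reacts far faster than the aroyl ester at −78 °C, and the cold acidic quench denies the basic medium in which the ester could migrate to the new oxygen.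

Step 9
Reactants: 15 (1S,2R)-1-hydroxy-1-[4-(TBSO)-2-methoxyphenyl]hex-5-en-2-yl 4-(TBSO)-3,5-dimethoxybenzoate
Product: 16 (1S,2R)-1-(TBSO)-1-[4-(TBSO)-2-methoxyphenyl]hex-5-en-2-yl 4-(TBSO)-3,5-dimethoxybenzoate
Conditions: TBSOTf, 2,6-lutidine, CH2Cl2, −78 to 0 °C
Reagents that add atoms: tert-butyldimethylsilyl trifluoromethanesulfonate CC(C)(C)[Si](C)(C)OS(=O)(=O)C(F)(F)F
Why: Silylation of a hindered secondary alcohol with a silyl triflate and a non-nucleophilic base, under which the neighbouring ester does not migrate; the cap later prevents lactol formation with the aldehyde and acyl migration.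

Step 10
Reactants: 16 (1S,2R)-1-(TBSO)-1-[4-(TBSO)-2-methoxyphenyl]hex-5-en-2-yl 4-(TBSO)-3,5-dimethoxybenzoate
Product: 18 (1S,2R)-1-(TBSO)-1-[4-(TBSO)-2-methoxyphenyl]-5-oxopentan-2-yl 4-(TBSO)-3,5-dimethoxybenzoate (the (4R,5S)-4-aroyloxy-5-aryl-5-silyloxypentanal), via vicinal diol 17 (not isolated)
Conditions: OsO4 (2 mol %), NaIO4, 2,6-lutidine, dioxane/H2O (3:1), rt
Reagents that add atoms: osmium tetroxide O=[Os](=O)(=O)=O; sodium periodate [Na+].[O-]I(=O)(=O)=O
Why: Lemieux–Johnson oxidation: the only alkene in the molecule is dihydroxylated and the diol is cleaved by periodate to the aldehyde with loss of one carbon, the lutidine buffer protects the silyl ethers, and neither stereocentre is α to the new carbonyl.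

Step 11
Reactants: 18 (1S,2R)-1-(TBSO)-1-[4-(TBSO)-2-methoxyphenyl]-5-oxopentan-2-yl 4-(TBSO)-3,5-dimethoxybenzoate; 5 7-methylocta-1,6-dien-3-one
Product: 21 (1S,2R)-1-(TBSO)-1-[4-(TBSO)-2-methoxyphenyl]-3-[3-(3-methylbut-2-enyl)-4-oxocyclohex-2-en-1-yl]propan-2-yl 4-(TBSO)-3,5-dimethoxybenzoate (both epimers at ring carbon 1), via keto aldehyde 19 (not isolated), via aldol adduct 20 (not isolated)
Conditions: 5 (1.5 equiv), (S)-2-(methoxydiphenylmethyl)pyrrolidine (10 mol %), ethyl 3,4-dihydroxybenzoate (20 mol %), CH2Cl2 (1 M), 4 °C to rt; volatiles removed; then pyrrolidine (0.3 equiv), AcOH (0.6 equiv), toluene, 50 °C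
Reagents that add atoms: none
Why: The secondary amine turns aldehyde 18 into its E-enamine, whose α-carbon adds to the vinyl terminus of 5 to give keto aldehyde 19 after hydrolysis; pyrrolidinium acetate then lets the ketone attack the aldehyde through its enamine on the prenyl-bearing side, and aldol 20 loses water to give enone 21. The closest known reaction type is the amine-catalysed Robinson annulation of unbranched aldehydes with methyl or ethyl vinyl ketone to 4-substituted and 2,4-disubstituted cyclohex-2-enones. Ring B closes in a 6-(enolendo)-exo-trig aldol mode, the nucleophilic C=C lying inside and the aldehyde C=O outside the new ring. The one new stereocentre, enone ring carbon 4, is left uncontrolled because step 13 removes it, so either enantiomer of the catalyst serves; the two stereocentres of 18 are not enolisable and the aroyloxy group is γ to the aldehyde, so neither epimerisation nor β-elimination can occur. The step needs a single annulation regiochemistry, secured because only the ketone α-methylene that carries the prenyl chain can reach the aldehyde through a six-membered transition state (the other would close a four-membered ring), and it needs the cross Michael addition to outrun aldehyde self-aldolisation, secured by the hindered diphenylprolinol ether, the catechol co-catalyst and an excess of 5. The non-basic amine/acid medium spares the aryl silyl ethers and the ester and leaves the prenyl alkene out of conjugation.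

Step 12
Reactants: 21 (1S,2R)-1-(TBSO)-1-[4-(TBSO)-2-methoxyphenyl]-3-[3-(3-methylbut-2-enyl)-4-oxocyclohex-2-en-1-yl]propan-2-yl 4-(TBSO)-3,5-dimethoxybenzoate
Product: 23 (1S,2R)-1-(TBSO)-1-[4-(TBSO)-2-methoxyphenyl]-3-[3-(3-methylbut-2-enyl)-4-(trimethylsilyloxy)cyclohexa-2,4-dien-1-yl]propan-2-yl 4-(TBSO)-3,5-dimethoxybenzoate, via lithium dienolate 22 (not isolated)
Conditions: LiN(i-Pr)2 (LDA), THF, −78 °C; then TMSCl, −78 to 0 °C; non-aqueous work-up
Reagents that add atoms: chlorotrimethylsilane C[Si](C)(C)Cl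
Why: Kinetic deprotonation of the enone at its α′-methylene and O-silylation give the cross-conjugated 2-silyloxy-1,3-diene; the aroyl ester has no α-hydrogen and is not attacked by the hindered amide at −78 °C.

Step 13
Reactants: 23 (1S,2R)-1-(TBSO)-1-[4-(TBSO)-2-methoxyphenyl]-3-[3-(3-methylbut-2-enyl)-4-(trimethylsilyloxy)cyclohexa-2,4-dien-1-yl]propan-2-yl 4-(TBSO)-3,5-dimethoxybenzoate
Product: 25 (1S,2R)-1-(TBSO)-1-[4-(TBSO)-2-methoxyphenyl]-3-[4-hydroxy-3-(3-methylbut-2-enyl)phenyl]propan-2-yl 4-(TBSO)-3,5-dimethoxybenzoate, via cross-conjugated dienone 24 (not isolated)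
Conditions: Pd(OAc)2 (1.05 equiv), MeCN, rt
Reagents that add atoms: none
Why: Saegusa–Ito oxidation: the silyl enol ether gives a palladium enolate, β-hydride elimination installs the second ring alkene, and the resulting 4-H cyclohexa-2,5-dienone tautomerises at once to the phenol, erasing the ring stereocentre; divalent palladium is used stoichiometrically without reoxidant so that the zerovalent palladium formed cannot turn over and attack the prenyl alkene.

Step 14
Reactants: 25 (1S,2R)-1-(TBSO)-1-[4-(TBSO)-2-methoxyphenyl]-3-[4-hydroxy-3-(3-methylbut-2-enyl)phenyl]propan-2-yl 4-(TBSO)-3,5-dimethoxybenzoate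
Product: 26 eryvarinol B, (1S,2R)-1-hydroxy-1-(4-hydroxy-2-methoxyphenyl)-3-[4-hydroxy-3-(3-methylbut-2-enyl)phenyl]propan-2-yl 4-hydroxy-3,5-dimethoxybenzoate
Conditions: Bu4NF, AcOH (1:1), THF, 0 °C to rt
Reagents that add atoms: none
Why: Fluoride-mediated cleavage of the two aryl silyl ethers and the benzylic silyl ether; buffering with acetic acid keeps alkoxide and phenoxide concentrations low, which guards against 1,2-migration of the syringate and against quinone methide formation at the electron-rich benzylic carbinol, so both stereocentres are retained.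

Compound list

1 | 2-methylbut-3-en-2-ol | CC(C)(O)C=C | starting material
2 | 3-(1-ethoxyethenyloxy)-3-methylbut-1-ene (mixed ketene acetal) | C=C(OCC)OC(C)(C)C=C | intermediate (not isolated)
3 | ethyl 5-methylhex-4-enoate | CCOC(=O)CCC=C(C)C | intermediate
4 | N-methoxy-N,5-dimethylhex-4-enamide | CON(C)C(=O)CCC=C(C)C | intermediate
5 | 7-methylocta-1,6-dien-3-one | C=CC(=O)CCC=C(C)C | intermediate
6 | syringic acid | COc1cc(C(=O)O)cc(OC)c1O | starting material
7 | tert-butyldimethylsilyl 4-(TBSO)-3,5-dimethoxybenzoate | COc1cc(C(=O)O[Si](C)(C)C(C)(C)C)cc(OC)c1O[Si](C)(C)C(C)(C)C | intermediate (not isolated)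
8 | 4-(TBSO)-3,5-dimethoxybenzoic acid | COc1cc(C(=O)O)cc(OC)c1O[Si](C)(C)C(C)(C)C | intermediate
9 | bis[4-(TBSO)-3,5-dimethoxybenzoyl] peroxide | COc1cc(C(=O)OOC(=O)c2cc(OC)c(O[Si](C)(C)C(C)(C)C)c(OC)c2)cc(OC)c1O[Si](C)(C)C(C)(C)C | intermediate
10 | 4-bromo-3-methoxyphenol | COc1cc(O)ccc1Br | starting material
11 | (4-bromo-3-methoxyphenoxy)(tert-butyl)dimethylsilane | COc1cc(O[Si](C)(C)C(C)(C)C)ccc1Br | intermediate
12 | hex-5-enal | C=CCCCC=O | starting material
13 | (2R)-1-oxohex-5-en-2-yl 4-(TBSO)-3,5-dimethoxybenzoate | O=C[C@@H](CCC=C)OC(=O)c1cc(OC)c(O[Si](C)(C)C(C)(C)C)c(OC)c1 | intermediate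
14 | [4-(TBSO)-2-methoxyphenyl]magnesium bromide | COc1cc(O[Si](C)(C)C(C)(C)C)ccc1[Mg]Br | intermediate (not isolated)
15 | (1S,2R)-1-hydroxy-1-[4-(TBSO)-2-methoxyphenyl]hex-5-en-2-yl 4-(TBSO)-3,5-dimethoxybenzoate | COc1cc(O[Si](C)(C)C(C)(C)C)ccc1[C@H](O)[C@@H](CCC=C)OC(=O)c1cc(OC)c(O[Si](C)(C)C(C)(C)C)c(OC)c1 | intermediate
16 | (1S,2R)-1-(TBSO)-1-[4-(TBSO)-2-methoxyphenyl]hex-5-en-2-yl 4-(TBSO)-3,5-dimethoxybenzoate | COc1cc(O[Si](C)(C)C(C)(C)C)ccc1[C@H](O[Si](C)(C)C(C)(C)C)[C@@H](CCC=C)OC(=O)c1cc(OC)c(O[Si](C)(C)C(C)(C)C)c(OC)c1 | intermediate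
17 | (1S,2R)-1-(TBSO)-1-[4-(TBSO)-2-methoxyphenyl]-5,6-dihydroxyhexan-2-yl 4-(TBSO)-3,5-dimethoxybenzoate (both C5 epimers) | COc1cc(O[Si](C)(C)C(C)(C)C)ccc1[C@H](O[Si](C)(C)C(C)(C)C)[C@@H](CCC(O)CO)OC(=O)c1cc(OC)c(O[Si](C)(C)C(C)(C)C)c(OC)c1 | intermediate (not isolated)
18 | (1S,2R)-1-(TBSO)-1-[4-(TBSO)-2-methoxyphenyl]-5-oxopentan-2-yl 4-(TBSO)-3,5-dimethoxybenzoate; as a pentanal, (4R,5S) | COc1cc(O[Si](C)(C)C(C)(C)C)ccc1[C@H](O[Si](C)(C)C(C)(C)C)[C@@H](CCC=O)OC(=O)c1cc(OC)c(O[Si](C)(C)C(C)(C)C)c(OC)c1 | intermediate (precursor of the key step)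
19 | (1S,2R)-1-(TBSO)-1-[4-(TBSO)-2-methoxyphenyl]-4-formyl-11-methyl-7-oxododec-10-en-2-yl 4-(TBSO)-3,5-dimethoxybenzoate (both C4 epimers) | COc1cc(O[Si](C)(C)C(C)(C)C)ccc1[C@H](O[Si](C)(C)C(C)(C)C)[C@@H](CC(C=O)CCC(=O)CCC=C(C)C)OC(=O)c1cc(OC)c(O[Si](C)(C)C(C)(C)C)c(OC)c1 | intermediate (not isolated)
20 | (1S,2R)-1-(TBSO)-1-[4-(TBSO)-2-methoxyphenyl]-3-[2-hydroxy-3-(3-methylbut-2-enyl)-4-oxocyclohexyl]propan-2-yl 4-(TBSO)-3,5-dimethoxybenzoate (ring stereoisomers) | COc1cc(O[Si](C)(C)C(C)(C)C)ccc1[C@H](O[Si](C)(C)C(C)(C)C)[C@@H](CC1CCC(=O)C(CC=C(C)C)C1O)OC(=O)c1cc(OC)c(O[Si](C)(C)C(C)(C)C)c(OC)c1 | intermediate (not isolated)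
21 | (1S,2R)-1-(TBSO)-1-[4-(TBSO)-2-methoxyphenyl]-3-[3-(3-methylbut-2-enyl)-4-oxocyclohex-2-en-1-yl]propan-2-yl 4-(TBSO)-3,5-dimethoxybenzoate (both epimers at ring carbon 1) | COc1cc(O[Si](C)(C)C(C)(C)C)ccc1[C@H](O[Si](C)(C)C(C)(C)C)[C@@H](CC1CCC(=O)C(CC=C(C)C)=C1)OC(=O)c1cc(OC)c(O[Si](C)(C)C(C)(C)C)c(OC)c1 | intermediate (product of the key step)
22 | lithium cross-conjugated dienolate of 21 | COc1cc(O[Si](C)(C)C(C)(C)C)ccc1[C@H](O[Si](C)(C)C(C)(C)C)[C@@H](CC1CC=C(O[Li])C(CC=C(C)C)=C1)OC(=O)c1cc(OC)c(O[Si](C)(C)C(C)(C)C)c(OC)c1 | intermediate (not isolated)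
23 | (1S,2R)-1-(TBSO)-1-[4-(TBSO)-2-methoxyphenyl]-3-[3-(3-methylbut-2-enyl)-4-(trimethylsilyloxy)cyclohexa-2,4-dien-1-yl]propan-2-yl 4-(TBSO)-3,5-dimethoxybenzoate | COc1cc(O[Si](C)(C)C(C)(C)C)ccc1[C@H](O[Si](C)(C)C(C)(C)C)[C@@H](CC1CC=C(O[Si](C)(C)C)C(CC=C(C)C)=C1)OC(=O)c1cc(OC)c(O[Si](C)(C)C(C)(C)C)c(OC)c1 | intermediate
24 | (1S,2R)-1-(TBSO)-1-[4-(TBSO)-2-methoxyphenyl]-3-[3-(3-methylbut-2-enyl)-4-oxocyclohexa-2,5-dien-1-yl]propan-2-yl 4-(TBSO)-3,5-dimethoxybenzoate | COc1cc(O[Si](C)(C)C(C)(C)C)ccc1[C@H](O[Si](C)(C)C(C)(C)C)[C@@H](CC1C=CC(=O)C(CC=C(C)C)=C1)OC(=O)c1cc(OC)c(O[Si](C)(C)C(C)(C)C)c(OC)c1 | intermediate (not isolated)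
25 | (1S,2R)-1-(TBSO)-1-[4-(TBSO)-2-methoxyphenyl]-3-[4-hydroxy-3-(3-methylbut-2-enyl)phenyl]propan-2-yl 4-(TBSO)-3,5-dimethoxybenzoate | COc1cc(O[Si](C)(C)C(C)(C)C)ccc1[C@H](O[Si](C)(C)C(C)(C)C)[C@@H](Cc1ccc(O)c(CC=C(C)C)c1)OC(=O)c1cc(OC)c(O[Si](C)(C)C(C)(C)C)c(OC)c1 | intermediate
26 | eryvarinol B | COc1cc(O)ccc1[C@H](O)[C@@H](Cc1ccc(O)c(CC=C(C)C)c1)OC(=O)c1cc(OC)c(O)c(OC)c1 | target

Total step count: 14.
Longest linear sequence: 10 steps (from syringic acid 6: steps 4, 5, 7, 8, 9, 10, 11, 12, 13, 14). The dienone branch (steps 1 to 3) and the aryl bromide (step 6) are convergent.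

Steps most likely to fail

1. Step 11. The cross Michael addition may be outrun by self-aldolisation of the hindered, heavily functionalised aldehyde or by polymerisation of the vinyl ketone, and ring closure or dehydration may stall under the mild amine/acid medium. Fallback: the catalytic domino is given up for a stoichiometric, stepwise Stork enamine sequence that separates the two bond formations. Setting out from aldehyde 18, condensation with pyrrolidine (1.1 equiv, 4 Å molecular sieves, benzene, rt) should give (1S,2R)-1-(TBSO)-1-[4-(TBSO)-2-methoxyphenyl]-5-(pyrrolidin-1-yl)pent-4-en-2-yl 4-(TBSO)-3,5-dimethoxybenzoate F1. This preformed E-enamine is added to dienone 5 in MeCN at rt and hydrolysed with AcOH/NaOAc/H2O, so that keto aldehyde 19 is isolated and purified. The ring is then closed in a separate flask with a reagent chosen for the aldol condensation alone (Bn2NH·CF3CO2H, benzene, 50 °C), which comes back to the route at enone 21.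

2. Step 7. Oxygen transfer from the electron-rich peroxide may be slow, so that peroxide decomposition competes, and the α-aroyloxy aldehyde may lose enantiopurity by enolisation. Fallback: C2 is taken from the chiral pool and the ester is made by ordinary acylation, setting out from acid 8 and returning at aldehyde 13. Commercial (R)-tert-butyldimethylsilyl glycidyl ether is opened at its terminal carbon with allylmagnesium chloride and catalytic CuI (THF, −30 °C) to give (2R)-1-(TBSO)hex-5-en-2-ol F2. Esterification with 8 (EDC·HCl, DMAP, CH2Cl2) should give (2R)-1-(TBSO)hex-5-en-2-yl 4-(TBSO)-3,5-dimethoxybenzoate F3. Acid-catalysed methanolysis (camphorsulfonic acid cat., MeOH/CH2Cl2, 0 °C) removes the primary alkyl silyl ether and leaves the aryl silyl ether, giving (2R)-1-hydroxyhex-5-en-2-yl 4-(TBSO)-3,5-dimethoxybenzoate F4. This alcohol is oxidised without delay with Dess–Martin periodinane (NaHCO3, CH2Cl2, 0 °C) to 13.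

3. Step 8. Facial selectivity may be poor if Felkin–Anh control by the acyloxy group is weak, and the ester may migrate to the new alkoxide or be attacked before the quench. Fallback: substrate control is replaced by catalyst control through an oxidation and reduction pair, setting out from the unseparated C1-epimer mixture of 15 and returning at 15. Dess–Martin periodinane (NaHCO3, CH2Cl2, 0 °C) converges both epimers on (2R)-1-[4-(TBSO)-2-methoxyphenyl]-1-oxohex-5-en-2-yl 4-(TBSO)-3,5-dimethoxybenzoate F5. Asymmetric transfer hydrogenation with RuCl[(R,R)-TsDPEN](p-cymene) in HCO2H/Et3N (5:2) at rt then sets C1 by aryl-directed hydride delivery, expected to give the 1S carbinol. The terminal alkene is not reduced, and the mildly acidic medium disfavours both C2 epimerisation and acyl migration.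

Further compounds
F1 | step 11 | (1S,2R)-1-(TBSO)-1-[4-(TBSO)-2-methoxyphenyl]-5-(pyrrolidin-1-yl)pent-4-en-2-yl 4-(TBSO)-3,5-dimethoxybenzoate (E-enamine of 18) | COc1cc(O[Si](C)(C)C(C)(C)C)ccc1[C@H](O[Si](C)(C)C(C)(C)C)[C@@H](C/C=C/N1CCCC1)OC(=O)c1cc(OC)c(O[Si](C)(C)C(C)(C)C)c(OC)c1
F2 | step 7 | (2R)-1-(TBSO)hex-5-en-2-ol | CC(C)(C)[Si](C)(C)OC[C@@H](CCC=C)O
F3 | step 7 | (2R)-1-(TBSO)hex-5-en-2-yl 4-(TBSO)-3,5-dimethoxybenzoate | CC(C)(C)[Si](C)(C)OC[C@@H](CCC=C)OC(=O)c1cc(OC)c(O[Si](C)(C)C(C)(C)C)c(OC)c1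
F4 | step 7 | (2R)-1-hydroxyhex-5-en-2-yl 4-(TBSO)-3,5-dimethoxybenzoate | OC[C@@H](CCC=C)OC(=O)c1cc(OC)c(O[Si](C)(C)C(C)(C)C)c(OC)c1
F5 | step 8 | (2R)-1-[4-(TBSO)-2-methoxyphenyl]-1-oxohex-5-en-2-yl 4-(TBSO)-3,5-dimethoxybenzoate | COc1cc(O[Si](C)(C)C(C)(C)C)ccc1C(=O)[C@@H](CCC=C)OC(=O)c1cc(OC)c(O[Si](C)(C)C(C)(C)C)c(OC)c1
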